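**Assumption:** the target SMILES has no stereocentre and no stereogenic alkene (the molecule is achiral), so there is no configuration to set; the route only has to deliver the correct constitution.

## Retrosynthetic overview

1. Target 16 ⇐ tris‑TIPS ether 15 by global desilylation with fluoride; no acid is used at the end because the 2'‑hydroxyisoflav‑3‑ene and the o‑prenylphenol are acid‑sensitive.
2. The pyran ring is cut at C3–C4 and O1–C2: salicylaldehyde 9 (A ring + C4) plus α‑arylvinyl iodide 14 (B ring + C2/C3). They are joined by vinyllithium addition, then o‑quinone methide formation and oxa‑6π ring closure.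
3. Aldehyde 9 ⇐ resorcinol: C2 lithiation/prenylation of the dimethyl ether, mono‑demethylation, TIPS protection, Ir C–H borylation/oxidation for the third oxygen, ortho‑formylation.
4. Iodide 14 ⇐ resorcinol: C‑acetylation, silylation, hydrazone, Barton vinyl iodide synthesis.
5. Ring order: both benzene rings come intact from resorcinol; the only ring built is the pyran ring, closed in the coupling step.

## Route

### Fragment A (steps 1–6)

**Step 1**
Reactants: 1 resorcinol
Product: 2, 1,3‑dimethoxybenzene
Conditions: Me2SO4, K2CO3, acetone, reflux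
Reagents that add atoms: dimethyl sulfate, COS(=O)(=O)OC
Why: Exhaustive Williamson O‑methylation of both phenols.

**Step 2**
Reactants: 2 1,3‑dimethoxybenzene; 3 prenyl bromide (1‑bromo‑3‑methylbut‑2‑ene)
Product: 4, 1,3‑dimethoxy‑2‑(3‑methylbut‑2‑en‑1‑yl)benzene
Conditions: n‑BuLi, THF, 0 °C → rt; then CuI (10 mol %), 3, −78 °C → rt
Reagents that add atoms: none other than 3
Why: Directed ortho‑metalation occurs at C2 between the two cooperating OMe groups, and the aryl copper/lithium species is alkylated by prenyl bromide at the primary carbon (SN2).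

**Step 3**
Reactants: 4
Product: 5, 3‑methoxy‑2‑(3‑methylbut‑2‑en‑1‑yl)phenol
Conditions: EtSNa (3 eq), DMF, 140 °C, N2; cold dilute HCl work‑up
Reagents that add atoms: none
Why: Nucleophilic (SN2) demethylation by thiolate stops cleanly at the mono‑phenol because the resulting phenoxide deactivates the second aryl methyl ether.

**Step 4**
Reactants: 5
Product: 6, [3‑methoxy‑2‑(3‑methylbut‑2‑en‑1‑yl)phenoxy]triisopropylsilane
Conditions: TIPSCl, imidazole, DMF, 40 °C
Reagents that add atoms: triisopropylsilyl chloride, CC(C)[Si](Cl)(C(C)C)C(C)C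
Why: Phenol silylation; the bulky TIPS ether later shields its ortho position and is removable with fluoride at the end.

**Step 5**
Reactants: 6
Product: 7, 3‑methoxy‑4‑(3‑methylbut‑2‑en‑1‑yl)‑5‑(triisopropylsilyloxy)phenol
Conditions: [Ir(OMe)(cod)]2 (1.5 mol %), dtbpy (3 mol %), B2pin2, MTBE, 60 °C; then 30 % H2O2, aq NaOH, THF, 0 °C (one pot)
Reagents that add atoms: hydrogen peroxide, OO (the new oxygen); B2pin2, CC1(C)OB(OC1(C)C)B1OC(C)(C)C(C)(C)O1 (boron is transient and not retained)
Why: Sterically controlled Ir‑catalysed C–H borylation hits the only C–H not ortho to a substituent (C5, para to the prenyl group), and basic peroxide oxidises the aryl boronate to the phenol without touching the trisubstituted alkene.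

**Step 6**
Reactants: 7; 8 paraformaldehyde
Product: 9, 2‑hydroxy‑6‑methoxy‑5‑(3‑methylbut‑2‑en‑1‑yl)‑4‑(triisopropylsilyloxy)benzaldehyde
Conditions: MgCl2, Et3N, (CH2O)n, MeCN, reflux
Reagents that add atoms: none other than 8
Why: Mg‑phenoxide‑directed ortho‑formylation (Casnati–Skattebøl) is ortho‑specific to the free OH and is expected to go to the OMe‑flanked carbon because the other ortho carbon is shielded by the TIPS ether.

### Fragment B (steps 7–10)

**Step 7**
Reactants: 1 resorcinol; 10 acetic acid
Product: 11, 1‑(2,4‑dihydroxyphenyl)ethanone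
Conditions: AcOH, fused ZnCl2, 140 °C
Reagents that add atoms: none other than 10
Why: Nencki (Friedel–Crafts) C‑acylation of resorcinol at C4, a classical high‑yielding preparation of resacetophenone.

**Step 8**
Reactants: 11
Product: 12, 1‑[2,4‑bis(triisopropylsilyloxy)phenyl]ethanone
Conditions: TIPSCl (2.5 eq), imidazole, DMAP (cat.), DMF, 60 °C
Reagents that add atoms: triisopropylsilyl chloride, CC(C)[Si](Cl)(C(C)C)C(C)C
Why: Silylation of both phenols; chloride/imidazole is used instead of the triflate to avoid silyl enol ether formation at the methyl ketone.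

**Step 9**
Reactants: 12
Product: 13, 1‑[2,4‑bis(triisopropylsilyloxy)phenyl]ethanone hydrazone (C=N geometry immaterial)
Conditions: N2H4·H2O (10 eq), Et3N, EtOH, 75 °C
Reagents that add atoms: hydrazine, NN
Why: Ketone–hydrazine condensation; excess hydrazine suppresses azine formation and the hindered aryl TIPS ethers tolerate the mildly basic medium.

**Step 10**
Reactants: 13
Product: 14, [4‑(1‑iodoethenyl)‑1,3‑phenylene]bis(oxy)bis(triisopropylsilane), i.e. 1‑iodo‑1‑[2,4‑bis(triisopropylsilyloxy)phenyl]ethene
Conditions: I2, tetramethylguanidine, Et2O/THF, 0 °C → rt, dark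
Reagents that add atoms: iodine, II
Why: Barton vinyl iodide synthesis: oxidation of the hydrazone to the diazo/α‑iodo cation and loss of a proton from the methyl group gives the 1‑iodoalkene.

### Coupling and end game (steps 11–12)

**Step 11**
Reactants: 9; 14
Product: 15, 3‑[2,4‑bis(triisopropylsilyloxy)phenyl]‑5‑methoxy‑6‑(3‑methylbut‑2‑en‑1‑yl)‑7‑(triisopropylsilyloxy)‑2H‑chromene
Conditions: 14 (1.3 eq), t‑BuLi (2.6 eq), THF/Et2O, −78 °C; add sodium phenoxide of 9 (NaH, THF), −78 → 0 °C; then AcOH quench, PPTS (cat.), 40 °C (one pot)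
Reagents that add atoms: none
Why: Iodine–lithium exchange gives the α‑arylvinyllithium, which adds 1,2 to the aldehyde; mild acid then ionises the very electron‑rich o‑hydroxybenzylic allylic alcohol to a vinyl o‑quinone methide that closes by oxa‑6π electrocyclisation to the 3‑aryl‑2H‑chromene.

**Step 12**
Reactants: 15
Product: 16, dehydroglyasperin C [3‑(2,4‑dihydroxyphenyl)‑5‑methoxy‑6‑(3‑methylbut‑2‑en‑1‑yl)‑2H‑chromen‑7‑ol]
Conditions: TBAF (3.5 eq), AcOH (3.5 eq), THF, 0 °C, Ar, degassed
Reagents that add atoms: none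
Why: Fluoride cleaves all three aryl TIPS ethers under buffered, non‑acidic conditions that leave the prenyl group and the isoflav‑3‑ene intact.

## Compound list

1 | resorcinol | Oc1cccc(O)c1 | starting material
2 | 1,3‑dimethoxybenzene | COc1cccc(OC)c1 | intermediate
3 | prenyl bromide (1‑bromo‑3‑methylbut‑2‑ene) | CC(C)=CCBr | starting material
4 | 1,3‑dimethoxy‑2‑(3‑methylbut‑2‑en‑1‑yl)benzene | COc1cccc(OC)c1CC=C(C)C | intermediate
5 | 3‑methoxy‑2‑(3‑methylbut‑2‑en‑1‑yl)phenol | COc1cccc(O)c1CC=C(C)C | intermediate
6 | [3‑methoxy‑2‑(3‑methylbut‑2‑en‑1‑yl)phenoxy]triisopropylsilane | COc1cccc(O[Si](C(C)C)(C(C)C)C(C)C)c1CC=C(C)C | intermediate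
7 | 3‑methoxy‑4‑(3‑methylbut‑2‑en‑1‑yl)‑5‑(triisopropylsilyloxy)phenol | COc1cc(O)cc(O[Si](C(C)C)(C(C)C)C(C)C)c1CC=C(C)C | intermediate
8 | paraformaldehyde (formaldehyde) | C=O | starting material
9 | 2‑hydroxy‑6‑methoxy‑5‑(3‑methylbut‑2‑en‑1‑yl)‑4‑(triisopropylsilyloxy)benzaldehyde | COc1c(C=O)c(O)cc(O[Si](C(C)C)(C(C)C)C(C)C)c1CC=C(C)C | intermediate
10 | acetic acid | CC(=O)O | starting material
11 | 1‑(2,4‑dihydroxyphenyl)ethanone | CC(=O)c1ccc(O)cc1O | intermediate
12 | 1‑[2,4‑bis(triisopropylsilyloxy)phenyl]ethanone | CC(=O)c1ccc(O[Si](C(C)C)(C(C)C)C(C)C)cc1O[Si](C(C)C)(C(C)C)C(C)C | intermediate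
13 | 1‑[2,4‑bis(triisopropylsilyloxy)phenyl]ethanone hydrazone | CC(=NN)c1ccc(O[Si](C(C)C)(C(C)C)C(C)C)cc1O[Si](C(C)C)(C(C)C)C(C)C | intermediate
14 | 1‑iodo‑1‑[2,4‑bis(triisopropylsilyloxy)phenyl]ethene | C=C(I)c1ccc(O[Si](C(C)C)(C(C)C)C(C)C)cc1O[Si](C(C)C)(C(C)C)C(C)C | intermediate
15 | 3‑[2,4‑bis(triisopropylsilyloxy)phenyl]‑5‑methoxy‑6‑(3‑methylbut‑2‑en‑1‑yl)‑7‑(triisopropylsilyloxy)‑2H‑chromene | COc1c2c(cc(O[Si](C(C)C)(C(C)C)C(C)C)c1CC=C(C)C)OCC(c1ccc(O[Si](C(C)C)(C(C)C)C(C)C)cc1O[Si](C(C)C)(C(C)C)C(C)C)=C2 | intermediate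
16 | dehydroglyasperin C | COc1c2c(cc(O)c1CC=C(C)C)OCC(c1ccc(O)cc1O)=C2 | target

## Summary

**Total step count:** 12 (fragment A: 6; fragment B: 4; coupling/ring closure: 1; deprotection: 1).

**Longest linear sequence:** 8 steps (steps 1–6, 11, 12).

**Steps most likely to fail, with fallbacks:**

1. **Step 11** (hindered vinyllithium addition, possible O→C silyl migration in the ortho‑silyloxy vinyllithium, one‑pot cyclisation). Fallback: join the same two rings through a 3‑arylcoumarin instead. Perkin condensation of 9 with 2,4‑bis(triisopropylsilyloxy)phenylacetic acid, DIBAL‑H reduction to the (Z)‑allylic diol, and Mitsunobu ring closure would give 15.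
2. **Step 6** (regioselectivity between the two ortho positions of phenol 7). Fallback: replace the phenoxide‑directed formylation with directed ortho‑metalation. MOM‑protect 7, lithiate between OMOM and OMe (the TIPS side is blocked), quench with DMF, and either remove the MOM group with mild acid or carry it into step 11, where the acid‑triggered cyclisation expels it.
3. **Step 5** (Ir borylation in the presence of the prenyl alkene). Fallback: introduce the third oxygen before the alkene.
   - Borylate/oxidise 2 to 3,5‑dimethoxyphenol and protect it as the TIPS ether.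
   - Lithiate between the two OMe groups and prenylate.
   - Treat with EtSNa (mono‑demethylation with desilylation) to give 5‑methoxy‑4‑prenylresorcinol.
   - Formylate (Vilsmeier) para to the hydroxyl next to the prenyl group, then selectively TIPS‑protect the non‑chelated 4‑OH to reach 9.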